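**Retrosynthetic overview**
- Ring C (the pyran) is opened at the O1–C2 bond: the chromene is the oxa-6π closure product of an ortho-quinone methide made from the 3′-prenyl dihydrochalcone and prenal. With C3′ blocked, only the linear chromene can form.
- The 3′-prenyl group is traced back through a [3,3] shift to the O4′–C(CH3)2 aryl ether bond, formed on the most acidic phenol by palladium catalysis (proposed new relay).
- The aryl ketone comes from resorcinol and 3-(4-hydroxyphenyl)propanoic acid by Friedel–Crafts acylation; no protecting groups are used.
- Ring order: rings A and B are bought as benzene rings; ring C is the only ring formed, in the last step.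

Assumption: the target has no stereocentre and no stereogenic double bond (it is achiral), so the compound as drawn is the single species to be made; primed locants refer to ring A (the acyl-bearing resorcinol ring), and ring B is the 4-hydroxyphenyl ring.

**Step 1**
Reactants: 1 resorcinol; 2 3-(4-hydroxyphenyl)propanoic acid
Product: 3 davidigenin (1-(2,4-dihydroxyphenyl)-3-(4-hydroxyphenyl)propan-1-one)
Conditions: BF3·OEt2 (neat, as solvent), 90 °C, 2 h; then 10% aq. NaOAc
Reagents that add atoms: 3-(4-hydroxyphenyl)propanoic acid (2), OC(=O)CCc1ccc(O)cc1
Why: Friedel–Crafts (Nencki-type) C-acylation in which BF3 activates the acid, resorcinol is attacked at C4 (ortho/para to both hydroxyls), the much less activated para-substituted phenol ring of 2 does not compete, and the product is shielded from a second acylation as its BF2 chelate until the aqueous quench; no stereocentre is formed.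

**Step 2**
Reactants: 3 davidigenin; 4 tert-butyl (2-methylbut-3-en-2-yl) carbonate
Product: 6 3′-prenyldavidigenin (1-[2,4-dihydroxy-3-(3-methylbut-2-en-1-yl)phenyl]-3-(4-hydroxyphenyl)propan-1-one), via O4′-(1,1-dimethylallyl) ether 5 (not isolated)
Conditions: 4 (1.1 equiv), Pd(PPh3)4 (3 mol %), THF, 0 °C → rt, 2 h; then toluene, 105 °C (sealed tube), 8 h
Reagents that add atoms: tert-butyl (2-methylbut-3-en-2-yl) carbonate (4), CC(C)(C)OC(=O)OC(C)(C)C=C
Why: Proposed new method: a one-flask dynamic O-to-C prenyl relay in which zerovalent palladium ionises 4 to a π-(1,1-dimethylallyl)palladium cation, the tert-butoxide released with CO2 deprotonates only the most acidic hydroxyl (O4′–H, para to the acyl group, pKa about 8 against about 10 for ring B, the 2′-OH being locked in the ketone chelate), the phenoxide forms the tertiary aryl ether 5 at the more substituted allyl terminus, and on warming 5 leaves the equilibrium irreversibly by an aromatic Claisen [3,3] shift sent to C3′ by chelation-induced bond fixation (as in the classic rearrangement of 4-O-allylresacetophenone to its 3-allyl isomer), while any linear O4′-prenyl ether is re-ionised by the retained palladium (the acyl-conjugated aryloxide is a good leaving group) and fed back to 5; the closest known reactions are the Tsuji–Trost O-tert-prenylation of simple phenols followed by a separate thermal Claisen rearrangement, and palladium-catalysed O-to-C allyl migrations of enol ethers; no stereocentre is formed.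

**Step 3**
Reactants: 6 3′-prenyldavidigenin; 7 3-methylbut-2-enal (prenal)
Product: 9 target chromene (1-[7-hydroxy-2,2-dimethyl-8-(3-methylbut-2-en-1-yl)-2H-chromen-6-yl]-3-(4-hydroxyphenyl)propan-1-one), via ortho-quinone methide 8 (not isolated)
Conditions: 7 (2.5 equiv), ethylenediammonium diacetate (20 mol %), xylene, 130 °C, 8 h
Reagents that add atoms: 3-methylbut-2-enal (7), CC(C)=CC=O
Why: Formal [3+3] chromene annulation (Knoevenagel-type condensation, then oxa-6π electrocyclisation) in which the iminium ion of prenal alkenylates C5′, the only free position ortho to a free phenol of ring A (C3′ is blocked and ring B is a simple phenol that does not react), loss of the amine gives the ortho-quinone methide 8, and its electrocyclisation forms the O–C(CH3)2 bond that closes ring C; no stereocentre is formed.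

**Compound list**
1 | resorcinol (benzene-1,3-diol) | Oc1cccc(O)c1 | starting material
2 | 3-(4-hydroxyphenyl)propanoic acid (phloretic acid) | OC(=O)CCc1ccc(O)cc1 | starting material
3 | davidigenin, 1-(2,4-dihydroxyphenyl)-3-(4-hydroxyphenyl)propan-1-one | O=C(CCc1ccc(O)cc1)c1ccc(O)cc1O | intermediate
4 | tert-butyl (2-methylbut-3-en-2-yl) carbonate | CC(C)(C)OC(=O)OC(C)(C)C=C | starting material
5 | 1-[2-hydroxy-4-[(2-methylbut-3-en-2-yl)oxy]phenyl]-3-(4-hydroxyphenyl)propan-1-one (not isolated) | C=CC(C)(C)Oc1ccc(C(=O)CCc2ccc(O)cc2)c(O)c1 | intermediate
6 | 1-[2,4-dihydroxy-3-(3-methylbut-2-en-1-yl)phenyl]-3-(4-hydroxyphenyl)propan-1-one | CC(C)=CCc1c(O)ccc(C(=O)CCc2ccc(O)cc2)c1O | intermediate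
7 | 3-methylbut-2-enal (prenal) | CC(C)=CC=O | starting material
8 | 3-hydroxy-4-[3-(4-hydroxyphenyl)propanoyl]-2-(3-methylbut-2-en-1-yl)-6-[(Z)-3-methylbut-2-en-1-ylidene]cyclohexa-2,4-dien-1-one (ortho-quinone methide, not isolated) | O=C(CCc1ccc(O)cc1)C1=C/C(=C/C=C(C)C)C(=O)C(CC=C(C)C)=C1O | intermediate
9 | 1-[7-hydroxy-2,2-dimethyl-8-(3-methylbut-2-en-1-yl)-2H-chromen-6-yl]-3-(4-hydroxyphenyl)propan-1-one (achiral) | CC(C)=CCc1c(O)c(C(=O)CCc2ccc(O)cc2)cc2c1OC(C)(C)C=C2 | target

**Totals**
Total step count: 3. Longest linear sequence: 3 steps (1 → 3 → 6 → 9).

**Steps most likely to fail (the route has three steps, ranked by risk)**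

Step 2 (proposed new method). Risks:
- loss of the π-prenyl unit as isoprene by β-hydride elimination;
- some O-alkylation of ring B;
- a minor share of [3,3] shift to C5′;
- a second prenylation of 6.

Fallback, known chemistry that replaces the O-to-C relay by direct C-alkylation: it sets out from 3 and comes back at 6. Compound 3 is stirred with prenyl bromide (1.0 equiv) in 10% aqueous KOH at 0 °C to rt. In water the 4′-phenoxide is alkylated on carbon, mainly at C3′ between the two oxygens, as known for resacetophenones and phloretin-type dihydrochalcones. Compound 6 is separated by chromatography from the 5′-isomer and O-prenyl ethers in modest yield. No compound outside the list is made (F0).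

Step 3. Risks:
- C5′ is the electronically less favoured ortho position (the quinone methide 8 breaks the chelate-fixed bond pattern), so condensation may be slow;
- prenal may self-condense.

Fallback, which makes the aryl ether bond first and lets a sigmatropic cascade build the ring: it sets out from 6 and comes back at 9. Compound 6 is O4′-alkylated with 3-chloro-3-methylbut-1-yne (K2CO3 1.0 equiv, KI, CuI 5 mol %, acetone, 55 °C) to give 1-[2-hydroxy-3-(3-methylbut-2-en-1-yl)-4-[(2-methylbut-3-yn-2-yl)oxy]phenyl]-3-(4-hydroxyphenyl)propan-1-one F2. Heating this ether in xylene at 140 °C gives 9 by propargyl Claisen shift to the free C5′, [1,5]-hydrogen shift and oxa-6π closure.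

Step 1. Risks:
- ester or oligomer formation from the hydroxy acid 2;
- incomplete conversion.

Fallback, a Houben–Hoesch reaction with a nitrile electrophile in place of the carboxylic acid: it sets out from 1 and comes back at 3. Compound 1 and commercial 3-(4-hydroxyphenyl)propanenitrile are treated with ZnCl2 and dry HCl in Et2O at 0 °C. The precipitated 1-(2,4-dihydroxyphenyl)-3-(4-hydroxyphenyl)propan-1-iminium chloride F1 is hydrolysed in water at 100 °C to 3.

**Further compounds**
F1 | step 1 | 1-(2,4-dihydroxyphenyl)-3-(4-hydroxyphenyl)propan-1-iminium chloride | [NH2+]=C(CCc1ccc(O)cc1)c1ccc(O)cc1O.[Cl-]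
F0 | step 2 | none | none
F2 | step 3 | 1-[2-hydroxy-3-(3-methylbut-2-en-1-yl)-4-[(2-methylbut-3-yn-2-yl)oxy]phenyl]-3-(4-hydroxyphenyl)propan-1-one | C#CC(C)(C)Oc1ccc(C(=O)CCc2ccc(O)cc2)c(O)c1CC=C(C)C
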